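Ring B is a 2H-pyran (O2–C1H2–C8a=C4a–C4=C3), the closed valence tautomer of the cis-dienone O=C3–C4=C4a–C8a=C1H2 whose carbons C4a and C8a are the fusion atoms with ring A. The route exploits this by disconnecting O2–C1 and C4a–C8a: in one palladium-mediated operation a 6-exo Heck cyclization joins C4a to C8a (ring A) and the resulting dienone closes by oxa-6π electrocyclization (ring B). The precursor is the open-chain (Z)-β-iodo dienone 24 with a terminal vinyl ketone (C8, C8a, C1), the C6 aroate, the C7 silyl ether and the protected acrylate; C6 and C7 come from a Sharpless epoxidation and an invertive epoxide opening by the aryl acid.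

Key step: step 17

Locants C1–C11 follow the 1H-isochromene numbering of the target throughout; ArCO = 3,4-bis[(tert-butyldimethylsilyl)oxy]-2-methoxy-6-methylbenzoyl, TBS = tert-butyldimethylsilyl, TES = triethylsilyl, TMSE = 2-(trimethylsilyl)ethyl.
Assumption: the configuration at C8 is inconsequential because C8 becomes the ketone in step 16, so the (R)-carbinol selected in step 10 serves only as a handle.

**Aryl acid (steps 1–3)**

Step 1
Reactants: 1 5-hydroxyvanillin
Product: 2 3,4-bis[(tert-butyldimethylsilyl)oxy]-5-methoxybenzaldehyde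
Conditions: TBSCl (2.5 equiv), imidazole (5 equiv), DMF, rt
Reagents that add atoms: tert-butyldimethylsilyl chloride, CC(C)(C)[Si](C)(C)Cl
Why: Imidazole-promoted O-silylation should mask both phenols as fluoride-labile, bulky ethers that do not coordinate lithium, which leaves the methoxy group as the only directing group for step 3.

Step 2
Reactants: 2 3,4-bis[(tert-butyldimethylsilyl)oxy]-5-methoxybenzaldehyde
Product: 4 1,2-bis[(tert-butyldimethylsilyl)oxy]-3-methoxy-5-methylbenzene, via benzylic alcohol 3 (not isolated)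
Conditions: H2 (3 atm), Pd/C (10 wt%), EtOAc–AcOH (10:1), rt
Reagents that add atoms: none
Why: Catalytic hydrogenation and then benzylic hydrogenolysis of the electron-rich benzylic alcohol should reduce the formyl group to methyl, and aryl silyl ethers are inert to H2 over Pd/C in a non-alcoholic solvent.

Step 3
Reactants: 4 1,2-bis[(tert-butyldimethylsilyl)oxy]-3-methoxy-5-methylbenzene
Product: 6 3,4-bis[(tert-butyldimethylsilyl)oxy]-2-methoxy-6-methylbenzoic acid, via aryllithium 5 (not isolated)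
Conditions: n-BuLi (1.3 equiv), TMEDA (1.3 equiv), Et2O, 0 °C; CO2 (g), −78 °C → rt; cold 1 M HCl
Reagents that add atoms: carbon dioxide, O=C=O
Why: Directed ortho-metalation by the methoxy group should lithiate the only free position next to it (between OMe and CH3), since the other ortho site carries a silyl ether, and carboxylation of the aryllithium gives the 2,6-disubstituted acid.

**Fumaric half-ester chloride (steps 4–5)**

Step 4
Reactants: 7 maleic anhydride
Product: 9 (E)-4-oxo-4-[2-(trimethylsilyl)ethoxy]but-2-enoic acid, via maleate half-ester 8 (not isolated)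
Conditions: Me3SiCH2CH2OH (1.0 equiv), DMAP (5 mol%), toluene, 60 °C; then I2 (5 mol%), visible light, rt → 60 °C
Reagents that add atoms: 2-(trimethylsilyl)ethanol, C[Si](C)(C)CCO
Why: Alcoholysis of the cyclic anhydride gives the Z half-ester, and reversible iodine-atom addition–elimination should equilibrate it to the thermodynamically favoured E (fumarate) isomer.

Step 5
Reactants: 9 (E)-4-oxo-4-[2-(trimethylsilyl)ethoxy]but-2-enoic acid
Product: 10 2-(trimethylsilyl)ethyl (E)-4-chloro-4-oxobut-2-enoate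
Conditions: (COCl)2 (1.2 equiv), DMF (cat.), CH2Cl2, 0 °C → rt; concentrated and used crude
Reagents that add atoms: oxalyl chloride, ClC(=O)C(=O)Cl
Why: Vilsmeier-type activation should convert the acid into its chloride without touching the TMSE ester or the E alkene.

**Main chain (steps 6–18)**

Step 6
Reactants: 11 4-(trimethylsilyl)but-3-yn-1-ol
Product: 13 ethyl (E)-2-methyl-6-(trimethylsilyl)hex-2-en-5-ynoate, via ynal 12 (not isolated)
Conditions: Dess–Martin periodinane (1.1 equiv), CH2Cl2, 0 °C → rt; then Ph3P=C(CH3)CO2Et (2.5 equiv), rt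
Reagents that add atoms: ethyl 2-(triphenylphosphoranylidene)propanoate, CCOC(=O)C(C)=P(c1ccccc1)(c1ccccc1)c1ccccc1
Why: Dess–Martin oxidation followed in the same flask by Wittig olefination with the stabilised ylide avoids isolating the isomerisation-prone 3-alkynal and should give the E trisubstituted enoate.

Step 7
Reactants: 13 ethyl (E)-2-methyl-6-(trimethylsilyl)hex-2-en-5-ynoate
Product: 14 (E)-2-methyl-6-(trimethylsilyl)hex-2-en-5-yn-1-ol
Conditions: i-Bu2AlH (2.2 equiv), CH2Cl2, −78 °C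
Reagents that add atoms: none
Why: 1,2-Reduction of the enoate by the aluminium hydride should give the allylic alcohol without touching the alkynylsilane or the alkene geometry.

Step 8
Reactants: 14 (E)-2-methyl-6-(trimethylsilyl)hex-2-en-5-yn-1-ol
Product: 15 (E)-2-methyl-6-(trimethylsilyl)hex-2-en-5-ynal
Conditions: MnO2 (activated, 15 equiv), CH2Cl2, rt
Reagents that add atoms: none
Why: Neutral allylic oxidation with MnO2 should give the enal without moving the skipped alkyne into conjugation.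

Step 9
Reactants: 15 (E)-2-methyl-6-(trimethylsilyl)hex-2-en-5-ynal
Product: 17 racemic (E)-4-methylocta-1,4-dien-7-yn-3-ol, via alkynylsilane 16 (not isolated)
Conditions: CH2=CHMgBr (1.3 equiv), THF, −78 → 0 °C; then MeOH, K2CO3 (0.3 equiv), rt; aq. NH4Cl
Reagents that add atoms: vinylmagnesium bromide, C=C[Mg]Br
Why: 1,2-Addition of the Grignard reagent to the enal installs C8a and C1 as a doubly allylic carbinol (racemic at C8), and carbonate-catalysed methanolysis of the C(sp)–Si bond frees the terminal alkyne.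

Step 10
Reactants: 17 racemic (E)-4-methylocta-1,4-dien-7-yn-3-ol
Product: 18 (1R)-1-[(2R,3R)-2-methyl-3-(prop-2-yn-1-yl)oxiran-2-yl]prop-2-en-1-ol
Conditions: Ti(OiPr)4 (0.15 equiv), D-(−)-diisopropyl tartrate (0.2 equiv), t-BuOOH (0.55 equiv), 4 Å MS, CH2Cl2, −20 °C; unreacted (S)-17 removed by chromatography
Reagents that add atoms: tert-butyl hydroperoxide, CC(C)(C)OO
Why: Sharpless asymmetric epoxidation run as a kinetic resolution: with the D-(−)-tartrate catalyst only the (R)-carbinol is epoxidised quickly, at its E-trisubstituted alkene and from the face fixed by the ligand, which should give the erythro (2R,3R)-oxirane and so sets C7 and the pre-inversion configuration of C6 by reagent control, while the (S)-alcohol and the slow monosubstituted vinyl group are left behind.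

Step 11
Reactants: 18 (1R)-1-[(2R,3R)-2-methyl-3-(prop-2-yn-1-yl)oxiran-2-yl]prop-2-en-1-ol; 6 3,4-bis[(tert-butyldimethylsilyl)oxy]-2-methoxy-6-methylbenzoic acid
Product: 19 (3R,4R,5S)-3,4-dihydroxy-4-methyloct-1-en-7-yn-5-yl 3,4-bis[(tert-butyldimethylsilyl)oxy]-2-methoxy-6-methylbenzoate
Conditions: Ti(OiPr)4 (1.5 equiv), 6 (1.5 equiv), CH2Cl2, rt
Reagents that add atoms: none
Why: Ti(OiPr)4-mediated opening of a 2,3-epoxy alcohol by a carboxylic acid: the titanium chelate directs the carboxylate to the distal secondary oxirane carbon (C6), SN2 inversion there sets (S)-C6 while the C7–O bond is untouched, and because the hindered acid reacts through its carboxylate oxygen its two ortho substituents do not block ester formation.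

Step 12
Reactants: 19 C7,C8-diol C6-aroate
Product: 20 (3R,4S,5S)-4-methyl-3,4-bis[(triethylsilyl)oxy]oct-1-en-7-yn-5-yl 3,4-bis[(tert-butyldimethylsilyl)oxy]-2-methoxy-6-methylbenzoate
Conditions: TESOTf (3 equiv), 2,6-lutidine (5 equiv), CH2Cl2, −78 → 0 °C
Reagents that add atoms: triethylsilyl trifluoromethanesulfonate, CC[Si](CC)(CC)OS(=O)(=O)C(F)(F)F
Why: The silyl triflate with 2,6-lutidine should silylate both the secondary allylic and the hindered tertiary hydroxyl, which blocks O-acylation at C8 and 5-exo oxa-Michael addition of the C7 hydroxyl to the ynone made next.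

Step 13
Reactants: 20 bis(triethylsilyl) ether alkyne; 10 2-(trimethylsilyl)ethyl (E)-4-chloro-4-oxobut-2-enoate
Product: 21 2-(trimethylsilyl)ethyl (2E,8S,9S,10R)-8-(ArCO-oxy)-9-methyl-4-oxo-9,10-bis[(triethylsilyl)oxy]dodeca-2,11-dien-5-ynoate
Conditions: PdCl2(PPh3)2 (3 mol%), CuI (6 mol%), Et3N (1.5 equiv), THF, rt
Reagents that add atoms: none
Why: Acyl Sonogashira coupling: the copper acetylide transmetalates to the acylpalladium chloride formed from 10 and reductive elimination gives the ynone, and the acid chloride has no α-hydrogen so no ketene pathway competes.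

Step 14
Reactants: 21 ynone
Product: 22 2-(trimethylsilyl)ethyl (2E,5Z,8S,9S,10R)-8-(ArCO-oxy)-6-iodo-9-methyl-4-oxo-9,10-bis[(triethylsilyl)oxy]dodeca-2,5,11-trienoate
Conditions: NaI (1.5 equiv), AcOH (5 equiv), MeCN, 0 °C → rt, dark; aq. NaHCO3/Na2S2O3
Reagents that add atoms: sodium iodide, [Na+].[I-]
Why: Conjugate hydroiodination of the ynone: iodide adds to the alkyne β-carbon C4a and anti protonation of the allenol should give the kinetic Z β-iodoenone (iodine cis to the C3 acyl group), the alkyne being the most electrophilic site and its vinyl iodide irreversible whereas iodide addition to the enoate reverts.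

Step 15
Reactants: 22 bis(triethylsilyl) (Z)-β-iodo dienone
Product: 23 2-(trimethylsilyl)ethyl (2E,5Z,8S,9R,10R)-8-(ArCO-oxy)-10-hydroxy-6-iodo-9-methyl-4-oxo-9-[(triethylsilyl)oxy]dodeca-2,5,11-trienoate
Conditions: PPTS (0.3 equiv), MeOH–CH2Cl2 (1:3), 0 °C
Reagents that add atoms: none
Why: Acid-catalysed methanolysis discriminates the silyl ethers by steric access, so the secondary allylic TES ether at C8 should be cleaved while the tertiary TES ether at C7 and the acid-stable aryl TBS ethers remain.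

Step 16
Reactants: 23 C8 allylic alcohol
Product: 24 2-(trimethylsilyl)ethyl (2E,5Z,8S,9S)-8-(ArCO-oxy)-6-iodo-9-methyl-4,10-dioxo-9-[(triethylsilyl)oxy]dodeca-2,5,11-trienoate
Conditions: Dess–Martin periodinane (1.5 equiv), NaHCO3, CH2Cl2, 0 °C → rt; used at once
Reagents that add atoms: none
Why: Buffered Dess–Martin oxidation of the secondary allylic alcohol should give the vinyl ketone under neutral conditions that the iodo dienone tolerates, and C7 has no hydrogen so no epimerisation or elimination is possible.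

Step 17
Reactants: 24 acyclic (Z)-β-iodo dienone vinyl ketone
Product: 26 (6S,7S)-7-methyl-8-oxo-3-{(1E)-3-oxo-3-[2-(trimethylsilyl)ethoxy]prop-1-en-1-yl}-7-[(triethylsilyl)oxy]-5,6,7,8-tetrahydro-1H-isochromen-6-yl 3,4-bis[(tert-butyldimethylsilyl)oxy]-2-methoxy-6-methylbenzoate, via trienone 25 (not isolated)
Conditions: Pd(OAc)2 (10 mol%), P(2-furyl)3 (25 mol%), Ag2CO3 (1.5 equiv), MeCN (degassed), 50 °C, dark
Reagents that add atoms: none
Why: Proposed new method: zerovalent palladium generated from Pd(OAc)2 and the phosphine should insert into the C4a–I bond with retention of the Z geometry, the alkenylpalladium should add syn across the vinyl ketone so that C4a bonds to the α-carbon C8a and palladium ends on C1, and loss of the single β-hydrogen (on C8a) should release trienone 25, whose cis-1-oxatriene O=C3–C4=C4a–C8a=C1H2 then closes thermally to the 2H-pyran. The closest known reaction types are exo-selective intramolecular Heck cyclizations of alkenyl or aryl halides onto the α-carbon of unsaturated carbonyl compounds and the spontaneous oxa-6π closure of cis-dienones to fused 2H-pyrans; their union in one flask from an open chain is the untested part. Ring A closes by 6-exo-trig carbopalladation (bond C4a–C8a) and ring B by disrotatory oxa-6π electrocyclization (bond O2–C1). No stereocentre is formed, and C6 and C7 are spectators because no bond to them is made or broken. The step needs 6-exo attack at C8a in preference to 7-endo attack at C1, which the shorter tether and the strain of the seven-membered alternative should secure against the electronic bias of the enone, and it needs the C3 acyl group cis to C8a, which the (Z)-iodide from step 14 and stereoretentive oxidative addition secure. Ag2CO3 abstracts iodide to give a fast-inserting cationic palladium and suppresses hydride re-addition, the weakly nucleophilic tri(2-furyl)phosphine avoids phosphine addition to the vinyl ketone, and closure is driven because C4a=C8a becomes endocyclic and conjugated with both the C8 ketone and O2.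

Step 18
Reactants: 26 fully silyl-protected target
Product: 27 (2E)-3-[(6S,7S)-6-[(3,4-dihydroxy-2-methoxy-6-methylbenzoyl)oxy]-7-hydroxy-7-methyl-8-oxo-5,6,7,8-tetrahydro-1H-isochromen-3-yl]prop-2-enoic acid (target)
Conditions: (Me2N)3S+ Me3SiF2− (TASF, 6 equiv), DMF, 0 °C → rt, argon; then AcOH, pH 5 buffer
Reagents that add atoms: none
Why: Fluoride-induced desilylation with an anhydrous, weakly basic fluoride source should cleave both aryl TBS ethers and the tertiary TES ether and fragment the TMSE ester (loss of ethene and Me3SiF) in one operation, leaving the hindered aryl ester and the pyran untouched.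

**Compound list**

1 | 5-hydroxyvanillin (3,4-dihydroxy-5-methoxybenzaldehyde) | COc1cc(C=O)cc(O)c1O | starting material
2 | 3,4-bis[(tert-butyldimethylsilyl)oxy]-5-methoxybenzaldehyde | COc1cc(C=O)cc(O[Si](C)(C)C(C)(C)C)c1O[Si](C)(C)C(C)(C)C | intermediate
3 | {3,4-bis[(tert-butyldimethylsilyl)oxy]-5-methoxyphenyl}methanol | COc1cc(CO)cc(O[Si](C)(C)C(C)(C)C)c1O[Si](C)(C)C(C)(C)C | intermediate (not isolated)
4 | 1,2-bis[(tert-butyldimethylsilyl)oxy]-3-methoxy-5-methylbenzene | COc1cc(C)cc(O[Si](C)(C)C(C)(C)C)c1O[Si](C)(C)C(C)(C)C | intermediate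
5 | {3,4-bis[(tert-butyldimethylsilyl)oxy]-2-methoxy-6-methylphenyl}lithium | COc1c([Li])c(C)cc(O[Si](C)(C)C(C)(C)C)c1O[Si](C)(C)C(C)(C)C | intermediate (not isolated)
6 | 3,4-bis[(tert-butyldimethylsilyl)oxy]-2-methoxy-6-methylbenzoic acid | COc1c(C(=O)O)c(C)cc(O[Si](C)(C)C(C)(C)C)c1O[Si](C)(C)C(C)(C)C | intermediate
7 | maleic anhydride | O=C1OC(=O)C=C1 | starting material
8 | (Z)-4-oxo-4-[2-(trimethylsilyl)ethoxy]but-2-enoic acid | C[Si](C)(C)CCOC(=O)/C=C\C(=O)O | intermediate (not isolated)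
9 | (E)-4-oxo-4-[2-(trimethylsilyl)ethoxy]but-2-enoic acid | C[Si](C)(C)CCOC(=O)/C=C/C(=O)O | intermediate
10 | 2-(trimethylsilyl)ethyl (E)-4-chloro-4-oxobut-2-enoate | C[Si](C)(C)CCOC(=O)/C=C/C(=O)Cl | intermediate
11 | 4-(trimethylsilyl)but-3-yn-1-ol | C[Si](C)(C)C#CCCO | starting material
12 | 4-(trimethylsilyl)but-3-ynal | C[Si](C)(C)C#CCC=O | intermediate (not isolated)
13 | ethyl (E)-2-methyl-6-(trimethylsilyl)hex-2-en-5-ynoate | CCOC(=O)/C(C)=C/CC#C[Si](C)(C)C | intermediate
14 | (E)-2-methyl-6-(trimethylsilyl)hex-2-en-5-yn-1-ol | OC/C(C)=C/CC#C[Si](C)(C)C | intermediate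
15 | (E)-2-methyl-6-(trimethylsilyl)hex-2-en-5-ynal | O=C/C(C)=C/CC#C[Si](C)(C)C | intermediate
16 | racemic (E)-4-methyl-8-(trimethylsilyl)octa-1,4-dien-7-yn-3-ol | C=CC(O)/C(C)=C/CC#C[Si](C)(C)C | intermediate (not isolated)
17 | racemic (E)-4-methylocta-1,4-dien-7-yn-3-ol | C=CC(O)/C(C)=C/CC#C | intermediate
18 | (1R)-1-[(2R,3R)-2-methyl-3-(prop-2-yn-1-yl)oxiran-2-yl]prop-2-en-1-ol | C=C[C@@H](O)[C@@]1(C)O[C@@H]1CC#C | intermediate
19 | (3R,4R,5S)-3,4-dihydroxy-4-methyloct-1-en-7-yn-5-yl 3,4-bis[(tert-butyldimethylsilyl)oxy]-2-methoxy-6-methylbenzoate | C=C[C@@H](O)[C@@](C)(O)[C@@H](OC(=O)c1c(C)cc(O[Si](C)(C)C(C)(C)C)c(O[Si](C)(C)C(C)(C)C)c1OC)CC#C | intermediate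
20 | (3R,4S,5S)-4-methyl-3,4-bis[(triethylsilyl)oxy]oct-1-en-7-yn-5-yl 3,4-bis[(tert-butyldimethylsilyl)oxy]-2-methoxy-6-methylbenzoate | C=C[C@@H](O[Si](CC)(CC)CC)[C@@](C)(O[Si](CC)(CC)CC)[C@@H](OC(=O)c1c(C)cc(O[Si](C)(C)C(C)(C)C)c(O[Si](C)(C)C(C)(C)C)c1OC)CC#C | intermediate
21 | 2-(trimethylsilyl)ethyl (2E,8S,9S,10R)-8-(ArCO-oxy)-9-methyl-4-oxo-9,10-bis[(triethylsilyl)oxy]dodeca-2,11-dien-5-ynoate | C=C[C@@H](O[Si](CC)(CC)CC)[C@@](C)(O[Si](CC)(CC)CC)[C@@H](OC(=O)c1c(C)cc(O[Si](C)(C)C(C)(C)C)c(O[Si](C)(C)C(C)(C)C)c1OC)CC#CC(=O)/C=C/C(=O)OCC[Si](C)(C)C | intermediate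
22 | 2-(trimethylsilyl)ethyl (2E,5Z,8S,9S,10R)-8-(ArCO-oxy)-6-iodo-9-methyl-4-oxo-9,10-bis[(triethylsilyl)oxy]dodeca-2,5,11-trienoate | C=C[C@@H](O[Si](CC)(CC)CC)[C@@](C)(O[Si](CC)(CC)CC)[C@@H](OC(=O)c1c(C)cc(O[Si](C)(C)C(C)(C)C)c(O[Si](C)(C)C(C)(C)C)c1OC)C/C(I)=C/C(=O)/C=C/C(=O)OCC[Si](C)(C)C | intermediate
23 | 2-(trimethylsilyl)ethyl (2E,5Z,8S,9R,10R)-8-(ArCO-oxy)-10-hydroxy-6-iodo-9-methyl-4-oxo-9-[(triethylsilyl)oxy]dodeca-2,5,11-trienoate | C=C[C@@H](O)[C@@](C)(O[Si](CC)(CC)CC)[C@@H](OC(=O)c1c(C)cc(O[Si](C)(C)C(C)(C)C)c(O[Si](C)(C)C(C)(C)C)c1OC)C/C(I)=C/C(=O)/C=C/C(=O)OCC[Si](C)(C)C | intermediate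
24 | 2-(trimethylsilyl)ethyl (2E,5Z,8S,9S)-8-(ArCO-oxy)-6-iodo-9-methyl-4,10-dioxo-9-[(triethylsilyl)oxy]dodeca-2,5,11-trienoate | C=CC(=O)[C@@](C)(O[Si](CC)(CC)CC)[C@@H](OC(=O)c1c(C)cc(O[Si](C)(C)C(C)(C)C)c(O[Si](C)(C)C(C)(C)C)c1OC)C/C(I)=C/C(=O)/C=C/C(=O)OCC[Si](C)(C)C | intermediate (key-step precursor)
25 | 2-(trimethylsilyl)ethyl (2E)-5-[(1Z,4S,5S)-5-(ArCO-oxy)-4-methyl-2-methylidene-3-oxo-4-[(triethylsilyl)oxy]cyclohexylidene]-4-oxopent-2-enoate | C=C1C(=O)[C@@](C)(O[Si](CC)(CC)CC)[C@@H](OC(=O)c2c(C)cc(O[Si](C)(C)C(C)(C)C)c(O[Si](C)(C)C(C)(C)C)c2OC)C/C1=C/C(=O)/C=C/C(=O)OCC[Si](C)(C)C | intermediate (not isolated)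
26 | (6S,7S)-7-methyl-8-oxo-3-{(1E)-3-oxo-3-[2-(trimethylsilyl)ethoxy]prop-1-en-1-yl}-7-[(triethylsilyl)oxy]-5,6,7,8-tetrahydro-1H-isochromen-6-yl 3,4-bis[(tert-butyldimethylsilyl)oxy]-2-methoxy-6-methylbenzoate | COc1c(O[Si](C)(C)C(C)(C)C)c(O[Si](C)(C)C(C)(C)C)cc(C)c1C(=O)O[C@H]1CC2=C(COC(/C=C/C(=O)OCC[Si](C)(C)C)=C2)C(=O)[C@@]1(C)O[Si](CC)(CC)CC | intermediate (key-step product)
27 | (2E)-3-[(6S,7S)-6-[(3,4-dihydroxy-2-methoxy-6-methylbenzoyl)oxy]-7-hydroxy-7-methyl-8-oxo-5,6,7,8-tetrahydro-1H-isochromen-3-yl]prop-2-enoic acid | COc1c(O)c(O)cc(C)c1C(=O)O[C@H]1CC2=C(COC(/C=C/C(=O)O)=C2)C(=O)[C@@]1(C)O | target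

**Step count and risks**

Total step count: 18 (3 for the aryl acid, 2 for the acid chloride, 13 in the main chain).
Longest linear sequence: 13 steps (steps 6–18, from 11).

Steps most likely to fail:

Step 17 (proposed cascade). The alkenylpalladium may insert in the 7-endo sense at C1, may lose its Z geometry before insertion, or the vinyl ketone may be consumed by base- or ligand-triggered oligomerisation before cyclization. The fallback sets out from 22 and closes ring A by a conventional 6-exo Heck cyclization onto the unactivated terminal alkene of the allylic silyl ether (Pd(OAc)2, P(2-furyl)3, Ag2CO3, MeCN, 60 °C), a well-established mode that forms the exocyclic 1,3-diene. Its cis-dienone should close to the pyran with C8 still at the carbinol level, 2-(trimethylsilyl)ethyl (2E)-3-[(6S,7S,8R)-6-(ArCO-oxy)-7-methyl-7,8-bis[(triethylsilyl)oxy]-5,6,7,8-tetrahydro-1H-isochromen-3-yl]prop-2-enoate F1. PPTS in MeOH–CH2Cl2 then frees the secondary allylic alcohol, 2-(trimethylsilyl)ethyl (2E)-3-[(6S,7R,8R)-6-(ArCO-oxy)-8-hydroxy-7-methyl-7-[(triethylsilyl)oxy]-5,6,7,8-tetrahydro-1H-isochromen-3-yl]prop-2-enoate F2, and Dess–Martin or MnO2 oxidation of this allylic alcohol comes back to the route at 26.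

Step 14. Iodide may also add to the fumaroyl alkene and reduce it, the kinetic Z iodide may equilibrate to E in acid, and the C8 silyl ether may be lost prematurely. The fallback sets out from 20 and makes the vinyl iodide before the electrophilic enoate exists. Coupling with acetyl chloride under the conditions of step 13 gives the methyl ynone (3R,4S,5S)-4-methyl-9-oxo-3,4-bis[(triethylsilyl)oxy]dec-1-en-7-yn-5-yl aroate F3. NaI/AcOH converts this simple ynone into the (Z)-β-iodo methyl enone (3R,4S,5S,7Z)-7-iodo-4-methyl-9-oxo-3,4-bis[(triethylsilyl)oxy]deca-1,7-dien-5-yl aroate F4. Kinetic enolisation of the methyl ketone (LiN(SiMe3)2, THF, −78 °C) and aldol addition to 2-(trimethylsilyl)ethyl glyoxylate F6 (from ozonolysis of 9, O3 then Me2S) give the aldol adduct 2-(trimethylsilyl)ethyl (5Z,8S,9S,10R)-8-(ArCO-oxy)-2-hydroxy-6-iodo-9-methyl-4-oxo-9,10-bis[(triethylsilyl)oxy]dodeca-5,11-dienoate F5 as a mixture of C2 epimers. Mesylation and elimination (MsCl, Et3N) give the E enoate and come back to the route at 22.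

Step 18. Basic fluoride may trigger vinylogous β-elimination of the C6 aroate through deprotonation at C5, the liberated catecholate may be oxidised by air, and the tertiary silyl ether may resist cleavage. The fallback sets out from 26 and avoids free phenoxide by staged, acid-side deprotection. Et3N·3HF (MeCN, rt) removes the three silyl ethers to give the trihydroxy ester 2-(trimethylsilyl)ethyl (2E)-3-[(6S,7S)-6-[(3,4-dihydroxy-2-methoxy-6-methylbenzoyl)oxy]-7-hydroxy-7-methyl-8-oxo-5,6,7,8-tetrahydro-1H-isochromen-3-yl]prop-2-enoate F7. Trifluoroacetic acid in CH2Cl2 (0 °C → rt) then cleaves the TMSE ester by acid-induced fragmentation and arrives at 27.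

Further compounds
F1 | step 17 | 2-(trimethylsilyl)ethyl (2E)-3-[(6S,7S,8R)-6-(ArCO-oxy)-7-methyl-7,8-bis[(triethylsilyl)oxy]-5,6,7,8-tetrahydro-1H-isochromen-3-yl]prop-2-enoate | COc1c(O[Si](C)(C)C(C)(C)C)c(O[Si](C)(C)C(C)(C)C)cc(C)c1C(=O)O[C@H]1CC2=C(COC(/C=C/C(=O)OCC[Si](C)(C)C)=C2)[C@@H](O[Si](CC)(CC)CC)[C@@]1(C)O[Si](CC)(CC)CC
F2 | step 17 | 2-(trimethylsilyl)ethyl (2E)-3-[(6S,7R,8R)-6-(ArCO-oxy)-8-hydroxy-7-methyl-7-[(triethylsilyl)oxy]-5,6,7,8-tetrahydro-1H-isochromen-3-yl]prop-2-enoate | COc1c(O[Si](C)(C)C(C)(C)C)c(O[Si](C)(C)C(C)(C)C)cc(C)c1C(=O)O[C@H]1CC2=C(COC(/C=C/C(=O)OCC[Si](C)(C)C)=C2)[C@@H](O)[C@@]1(C)O[Si](CC)(CC)CC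
F3 | step 14 | (3R,4S,5S)-4-methyl-9-oxo-3,4-bis[(triethylsilyl)oxy]dec-1-en-7-yn-5-yl 3,4-bis[(tert-butyldimethylsilyl)oxy]-2-methoxy-6-methylbenzoate | C=C[C@@H](O[Si](CC)(CC)CC)[C@@](C)(O[Si](CC)(CC)CC)[C@@H](OC(=O)c1c(C)cc(O[Si](C)(C)C(C)(C)C)c(O[Si](C)(C)C(C)(C)C)c1OC)CC#CC(C)=O
F4 | step 14 | (3R,4S,5S,7Z)-7-iodo-4-methyl-9-oxo-3,4-bis[(triethylsilyl)oxy]deca-1,7-dien-5-yl 3,4-bis[(tert-butyldimethylsilyl)oxy]-2-methoxy-6-methylbenzoate | C=C[C@@H](O[Si](CC)(CC)CC)[C@@](C)(O[Si](CC)(CC)CC)[C@@H](OC(=O)c1c(C)cc(O[Si](C)(C)C(C)(C)C)c(O[Si](C)(C)C(C)(C)C)c1OC)C/C(I)=C/C(C)=O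
F5 | step 14 | 2-(trimethylsilyl)ethyl (5Z,8S,9S,10R)-8-(ArCO-oxy)-2-hydroxy-6-iodo-9-methyl-4-oxo-9,10-bis[(triethylsilyl)oxy]dodeca-5,11-dienoate (C2 epimers) | C=C[C@@H](O[Si](CC)(CC)CC)[C@@](C)(O[Si](CC)(CC)CC)[C@@H](OC(=O)c1c(C)cc(O[Si](C)(C)C(C)(C)C)c(O[Si](C)(C)C(C)(C)C)c1OC)C/C(I)=C/C(=O)CC(O)C(=O)OCC[Si](C)(C)C
F6 | step 14 | 2-(trimethylsilyl)ethyl glyoxylate | C[Si](C)(C)CCOC(=O)C=O
F7 | step 18 | 2-(trimethylsilyl)ethyl (2E)-3-[(6S,7S)-6-[(3,4-dihydroxy-2-methoxy-6-methylbenzoyl)oxy]-7-hydroxy-7-methyl-8-oxo-5,6,7,8-tetrahydro-1H-isochromen-3-yl]prop-2-enoate | COc1c(O)c(O)cc(C)c1C(=O)O[C@H]1CC2=C(COC(/C=C/C(=O)OCC[Si](C)(C)C)=C2)C(=O)[C@@]1(C)O
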